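The numbers come from no measurement, and the outcome is calculated.

Over 4.0 d, you suspect, the way of feeding these flasks counts for little, and you asked for a quick number, so here is the card and then what we reckon.

    starting material + free enzyme ⇌ first complex (K1 = 8.5 M⁻¹, k1 = 1.2 × 10⁵ M⁻¹ h⁻¹)
    first complex → loaded enzyme + first product (k2 = 2200 h⁻¹)
    second substrate + loaded enzyme ⇌ second complex (K3 = 2.1 M⁻¹, k3 = 8100 M⁻¹ h⁻¹)
    second complex → free enzyme + target (k4 = 430 h⁻¹)
    precatalyst → free enzyme (k5 = 0.49 h⁻¹)
    second substrate + target → over-reaction product (k6 = 0.23 M⁻¹ h⁻¹)

| setting | elm | larch | maple | cedar | oak |
|---|---|---|---|---|---|
| starting material | 0.20 M (in portions, 4, over 2.5 d) | 0.20 M | 0.20 M (fed, over 6.0 h) | 0.20 M | 0.20 M (fed, over 2.5 d) |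
| second substrate | 0.300 M | 0.300 M | 0.300 M | 0.300 M (fed, over 2.5 d) | 0.300 M |
| precatalyst | 0.10 mM | 0.10 mM | 0.10 mM | 0.10 mM | 0.10 mM |
| time | 4.0 d | 4.0 d | 4.0 d | 4.0 d | 4.0 d |
| remark | first portion at the start, last at 2.5 d | everything together at the start | all else is in the flask from the start; the feed brings no volume worth counting | all else is in the flask from the start; the feed brings no volume worth counting | all else is in the flask from the start; the feed brings no volume worth counting |

1. the flask that comes out highest in amount of target, in percent of the starting material charged, or "all alike" when all lie within 1.5 percentage points (elm / larch / maple / cedar / oak / all alike)
2. target at the end, in percent of the starting material charged, elm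
3. target at the end, in percent of the starting material charged, larch
4. target at the end, in percent of the starting material charged, maple
5. target at the end, in percent of the starting material charged, cedar
6. target at the end, in percent of the starting material charged, oak

1. Each target takes one second substrate and each over-reaction product takes one more, and the second substrate's excess over the starting material is 50.0% of the starting charge. We therefore call the floor 50.0% the fraction of the charge that stays target once the whole excess has gone into over-reaction; the catalyst's 0.0500% of the charge we neglect.

2. The same balance gives the rule we carry: in a flask whose starting material has turned over completely, target equals the floor plus the second substrate still free, both counted as fractions of the starting charge, since each over-reaction removes one of each and leaves their difference at the floor.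

3. Step 6 runs at 0.23 M⁻¹ h⁻¹ times second substrate times target, and we treat it as second order, with neither partner in large excess; the 0.42 d in which target would halve at the charged concentrations is shorter than the 4.0 d we have, but it belongs to the charged level of second substrate, which falls as conversion spends it, so we do not take it as the half-life of target in the flask.

4. The ratio of leftover to target falls exponentially, at 0.23 M⁻¹ h⁻¹ times the floor's concentration. If we take conversion as instant, that ratio starts at 50.0% and reaches 0.0550 at the end, which puts target at the floor divided by one minus that ratio, 52.9%, and this is our number for larch and maple. In larch that ratio halves in 1.26 d, and cedar's feed of second substrate runs 2.5 d, longer than that, so we look for cedar above that figure, though we carry no number for it by hand.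

5. The forecast names cedar, with 52.5% for elm, 53% for larch, 53% for maple, 57% for cedar and 52% for oak, on the ground that “Only feeding the second substrate keeps its level low while target builds”.

The highest flask is cedar, as the forecast has it, at 58.2%, against 49.4% for elm, 53.0% for larch, 53.1% for maple and 52.5% for oak. At 4.00 d cedar holds 0% of its starting material and 5.5% of its own charge of second substrate. That leftover is 8.21% of the starting charge, and on the floor of 50.0% it makes 58.2%. Larch, with 2.0% left, makes 53.0% the same way. At 40.0 d elm stands at 50.0%, on the floor.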